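We put south-east first, and we let a count of lifetimes of Z carry that choice.

| flask | G | temperature | remark | time |
|---|---|---|---|---|
| winter | 0.20 M | 84 °C | run made earlier |  |
| autumn | 0.30 M | 125 °C | run made earlier |  |
| west | 0.40 M | 140 °C |  | 10 h |
| south-west | 0.40 M | 90 °C |  | 10 h |
| north-east | 0.40 M | 65 °C |  | 10 h |
| south-east | 0.40 M | 115 °C |  | 10 h |

- winter (time / h: Z / %, G / %): 12.0: 4, 96; 20.0: 33, 70; 30.0: 93, 8; 50.0: 99, 0; 60.0: 104, 1; 96.0: 101, 0; 144: 101, 1
- autumn (time / h: Z / %, G / %): 3.00: 102, 1; 6.00: 100, 0; 8.00: 98, 0; 12.0: 97, 0; 15.0: 93, 3; 20.0: 96, 0

(standard deviation of a reading: 2 percentage points)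

1. the flask that comes out highest in amount of Z, in percent of the G charged, or "all alike" when all lie within 1.5 percentage points (west / south-west / north-east / south-east / all alike)
2. Z at the end, in percent of the G charged, west
3. Z at the end, in percent of the G charged, south-west
4. Z at the end, in percent of the G charged, north-east
5. Z at the end, in percent of the G charged, south-east

- steps that have been proposed: G + Z -> 2 Z; G -> Z; Z -> E

Winter shows G turning into Z after a slow start, the induction period, and autumn shows Z sinking afterwards, which we take to be the proposed step to E. So we look for the flask that has finished G by 10 h and spent few lifetimes of Z. Winter gives the first part: drawn on the logarithm of Z over G between 20.0 h and 30.0 h, Z equals G near 22.3 h. If growth feeds on Z, its speed goes with the charge, and at 0.40 M that midpoint moves to about 11.2 h at winter's temperature. North-east, colder than winter, should still be in its slow start at 10 h. South-west, hotter than winter, should stand on the steep rise, short of finished. South-east and west should finish early.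

Between those two we look at the fade. We read its rate twice from separate pairs of autumn readings, where G reads 3 % at most. The outer pair, 3.00 h and 20.0 h, gives 0.00357 h⁻¹. The inner pair, 8.00 h and 15.0 h, gives 0.00748 h⁻¹, twice as much, so they part. Yet their drops are close, 6 percentage points and 5 points, against a scatter of 2 points per reading, and the outer span is 2.43 times as long. The inner pair's late row also reads G at 3 %, where G read 0 % at 12.0 h, so that row shows its scatter openly. The inner pair cheats, and we keep the outer one.

The fade count, the number of lifetimes of Z passing in the flask's time, is that rate times 10 h: 0.0357, a loss of 3.50 % of the charge at autumn's temperature. South-east, colder than autumn, should lose less, which by this reckoning puts its Z above 96.5 %. West, hotter, should lose more.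

The forecast also names south-east, “complete, with little decay”, at 97.5 %, with 88 % in west, 92 % in south-west and 0.2 % in north-east. The flasks give south-east highest at 98.7 %, then 91.3 % in south-west, 85.3 % in west and 0.0563 % in north-east.

    G + Z → 2 Z (k = 2.48 L mol⁻¹ h⁻¹, Ea = 80.0 kJ mol⁻¹)
    G → Z (k = 5.12 × 10⁻⁴ h⁻¹, Ea = 122 kJ mol⁻¹)
    Z → E (k = 9.25 × 10⁻⁵ h⁻¹, Ea = 129 kJ mol⁻¹)
    (constants at 90 °C)

In south-east, G is under a fiftieth of its charge by 1.93 h, while the half-life of Z on its way to E, taken at 1.22 h, is 20 d, far longer than the 10 h of the run. In south-east that half-life makes 0.0145 lifetimes, fewer than the fade count of 0.0357, and E ends at 1.26 %. The south-east recipe at 130 °C, hotter than autumn, ends with more E than the 3.50 % reckoned for autumn's temperature, at 5.94 %, and Z at 94.1 %.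

The numbers in the tables were generated by integration with made-up constants; noise was put on by code.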